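5 questions are put to 4 set-ups with the same charge, and one time scale, the life of the pool of L, is carried through the reckoning.

| flask | L | remark | time |
|---|---|---|---|
| beta | 0.80 M | run made earlier |  |
| gamma | 1.2 M | run made earlier |  |
| summer | 0.80 M | a single well-mixed tank run continuously and read at steady state, 40 h in it on average |  |
| autumn | 0.80 M | a closed flask charged with all of it at once and left for 40 h | 40 h |
| dusk | 0.80 M | plug flow through a tube for 40 h, no back-mixing | 40 h |
| dawn | 0.80 M | one stirred flow tank at steady state, fed with the mixture as stated, mean residence time 400 h |  |

- beta (time / h: X / %, L / %): 2.00: 0, 64; 6.00: 3, 53; 12.0: 16, 42; 15.0: 19, 41; 25.0: 42, 28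
- gamma (time / h: X / %, L / %): 0.833: 1, 69; 1.50: 0, 65; 2.50: 2, 63; 3.00: 0, 63; 4.00: 1, 58

(standard deviation of a reading: 1.5 percentage points)

- the stated concentrations are those of everything mixed, before any reaction; amounts are the same in each set-up
- the earlier runs were read with a standard deviation of 1.5 percentage points
- the earlier runs were made in a closed, stirred flask

- the set-up with the highest amount of X at the outlet or at the end, in percent of the L put in ("none" if the first two lie within 2 percentage points) (summer / autumn / dusk / dawn / none)
- amount of X at the outlet or at the end, in percent of the L put in, summer
- amount of X at the outlet or at the end, in percent of the L put in, autumn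
- amount of X at the outlet or at the end, in percent of the L put in, dusk
- amount of X at the outlet or at the end, in percent of the L put in, dawn

The fastest rung is the early drop of L. L stands at 64 % of its charge after 2.00 h in the beta run and at 63 % after 2.50 h in the gamma run, although cL was 0.80 M in one and 1.2 M in the other. This reads as a pre-equilibrium of L with an unseen partner, and the two then fall together as a pool.

The next rung is the lag of X. In the beta run the line through the X readings at 12.0 h and 25.0 h reaches zero at 4.00 h.

Slower still is the pool. Its fall between the first and last beta readings gives 27.8 h: this is the pool lifetime, the mean time a portion stays in L and its fast partner. As a reading it carries their scatter, and it is longer than the lag.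

The reckoning here runs on that lifetime. Autumn and dusk give each portion the same 40 h, so an exponential fall over that time leaves 23.7 % of the pool as charged in each. Carried from the beta reading at 2.00 h, L comes to 16.3 % in each. A stirred tank leaves T/(T+τ) of the pool: 41.0 % in summer and 6.50 % in dawn. Dawn leaves the smallest pool, since its 400 h is far beyond the lifetime, and summer leaves the largest.

The forecast reads “a fast first-order equilibrium” and gives 47 % for summer, 63 % for autumn, 63 % for dusk and 91 % for dawn, naming dawn. Its pool constant is 0.034 per hour, where the reading here gives 0.0360 /h.

    L ⇌ G (K = 0.440, k = 0.0120 /min)
    D → X (k = 0.00540 /min)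
    L + E → J (k = 5.70 × 10⁻⁴ /M/min)
    L → E (k = 8.90 × 10⁻⁴ /min)
    Q → D (k = 0.00640 /min)
    E → Z (k = 2.30 × 10⁻⁴ /min)
    E → Q (k = 0.00660 /min)

The flasks give 46.2 % in summer, 63.9 % in autumn, 63.9 % in dusk and 88.2 % in dawn, so dawn stands highest. In autumn at 12.9 h, E goes on to Q 29 times as fast as it goes to Z. Carried from 2.00 h with the lifetime 27.8 h, L comes to 16.3 % at 40.0 h in autumn, where the flask holds 15.2 %. The same reckoning comes to 40.1 % for the same flask stopped at 15 h, where it holds 39 %.

The data stem from a simulated flask from invented constants; the scatter is artificial.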